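**Retrosynthetic overview** (flavonoid locants: ring C = O1, C2, C3, C4; ring A = C4a–C8a; ring B = C1'–C6')
1. The strategy rests on ring B being a resorcinol bonded to C2 through C1', the carbon between its two oxygens O2' and O6', with O2' tied to C4 as the bridging hemiketal.
2. After a last O6'–Si cleavage, one step is cut at C1'–C2', C2'–C3', C5'–C6' (ring B) and O2'–C4 (hemiketal ring), back to the C2 siloxyalkyne 24 and vinylketene from cyclobutenone 27.
3. 24 comes from the terminal alkyne by acetylide oxidation and O-silylation, run at the C4 alcohol level (TMS ether) because a C4 ketone β to the aryloxy group would enolise and open ring C under the amide base; MnO2 then restores the ketone.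
4. C2 is set by copper-catalysed enantioselective alkynylation of chromone 12, which is built from 5-methoxyresorcinol by Hoesch acylation, C8 prenylation (O-1,1-dimethylallyl ether, Claisen shift), chromenylation with prenal and enaminone cyclisation.
5. Ring order: ring A (given), dimethylpyran ring, ring C, then ring B and the O2'–C4 ring together.

Key step: step 14

Assumption 1: the copper–ligand pair is used in the enantiomeric form that delivers the 2R product; (R)-StackPhos is written, and its mirror image is used if the first run shows the opposite sense.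
Assumption 2: tert-butyl 2-methylbut-3-en-2-yl carbonate 4 is taken as a purchasable reagent.
Remark: names of 12–24 use pyrano[3,2-g]chromene numbering, in which O1, C2, C3 and C4 are the same atoms as in flavonoid numbering.

**Step 1**
Reactants: 1 5-methoxyresorcinol
Product: 3 1-(2,4-dihydroxy-6-methoxyphenyl)ethanone, via iminium chloride 2 (not isolated)
Conditions: MeCN, ZnCl2, HCl (g), Et2O, 0 °C; then H2O, 100 °C
Reagents that add atoms: acetonitrile (CC#N); water (O)
Why: Hoesch acylation: the nitrilium electrophile attacks the ring carbon that lies between a hydroxyl and the methoxyl and para to the other hydroxyl (two such positions, para-hydroxyl activation), giving iminium salt 2, which water hydrolyses to the ketone, and the minor 2,6-dihydroxy-4-methoxy isomer should be removed by crystallisation.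

**Step 2**
Reactants: 3 1-(2,4-dihydroxy-6-methoxyphenyl)ethanone; 4 tert-butyl 2-methylbut-3-en-2-yl carbonate
Product: 5 1-[2-hydroxy-6-methoxy-4-(2-methylbut-3-en-2-yloxy)phenyl]ethanone
Conditions: Pd(PPh3)4 (cat.), THF, 0 °C
Reagents that add atoms: none
Why: Tsuji–Trost O-allylation: zerovalent palladium ionises the tertiary carbonate with loss of CO2, the tert-butoxide set free deprotonates the more acidic, non-chelated 4-hydroxyl, and the phenoxide attacks the more substituted allyl terminus at low temperature to give the tertiary ether, while the 2-hydroxyl stays hydrogen-bonded to the acetyl group.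

**Step 3**
Reactants: 5 1-[2-hydroxy-6-methoxy-4-(2-methylbut-3-en-2-yloxy)phenyl]ethanone
Product: 7 1-[2,4-dihydroxy-6-methoxy-3-(3-methylbut-2-en-1-yl)phenyl]ethanone, via Claisen dienone 6 (not isolated)
Conditions: xylene, 130 °C
Reagents that add atoms: none
Why: Aromatic Claisen rearrangement: the [3,3] shift inverts the allyl unit to the normal prenyl group and goes to C3 rather than C5 because chelation of the 2-hydroxyl to the acetyl group localises the C3–C4 double bond (bond fixation), after which dienone 6 tautomerises to the phenol.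

**Step 4**
Reactants: 7 1-[2,4-dihydroxy-6-methoxy-3-(3-methylbut-2-en-1-yl)phenyl]ethanone; 8 3-methylbut-2-enal
Product: 10 1-[7-hydroxy-5-methoxy-2,2-dimethyl-8-(3-methylbut-2-en-1-yl)-2H-chromen-6-yl]ethanone, via quinone methide 9 (not isolated)
Conditions: ethylenediammonium diacetate (cat.), xylene, 140 °C
Reagents that add atoms: none
Why: Chromenylation by Knoevenagel-type condensation and oxa-6π electrocyclisation: the only free position ortho to the 4-hydroxyl (C5) condenses with the enal, water is lost to give quinone methide 9, and its dienone oxygen closes on the dimethyl-substituted terminus to form the 2,2-dimethylpyran ring.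

**Step 5**
Reactants: 10 1-[7-hydroxy-5-methoxy-2,2-dimethyl-8-(3-methylbut-2-en-1-yl)-2H-chromen-6-yl]ethanone
Product: 12 5-methoxy-8,8-dimethyl-10-(3-methylbut-2-en-1-yl)-4H,8H-pyrano[3,2-g]chromen-4-one, via enaminone 11 (not isolated)
Conditions: Me2NCH(OMe)2, PhMe, 100 °C; then 2 M HCl, CH2Cl2, rt
Reagents that add atoms: N,N-dimethylformamide dimethyl acetal (COC(OC)N(C)C)
Why: Enaminone route to chromones: the acetyl methyl group condenses with the amide acetal to give 11, and acid then promotes conjugate addition of the chelated phenol and loss of dimethylamine, which closes ring C as the 2,3-unsubstituted chromone.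

**Step 6**
Reactants: 12 5-methoxy-8,8-dimethyl-10-(3-methylbut-2-en-1-yl)-4H,8H-pyrano[3,2-g]chromen-4-one; 13 trimethylsilylacetylene
Product: 16 (2R)-5-methoxy-8,8-dimethyl-10-(3-methylbut-2-en-1-yl)-2-[(trimethylsilyl)ethynyl]-2,3-dihydro-4H,8H-pyrano[3,2-g]chromen-4-one, via benzopyrylium triflate 14 (not isolated), via silyl enol ether 15 (not isolated)
Conditions: CuI (cat.), (R)-StackPhos (cat.), i-Pr2NEt, TBSOTf, PhMe, −78 °C; then 2 M HCl, THF, 0 °C
Reagents that add atoms: none
Why: Copper-catalysed enantioselective alkynylation of a chromone through its 4-silyloxybenzopyrylium ion: TBSOTf converts 12 into 14, the copper acetylide carrying the chiral P,N-ligand adds to C2 on the face selected by the ligand to set the 2R centre in enol ether 15, and dilute acid releases the ketone without touching C2.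

**Step 7**
Reactants: 16 (2R)-5-methoxy-8,8-dimethyl-10-(3-methylbut-2-en-1-yl)-2-[(trimethylsilyl)ethynyl]-2,3-dihydro-4H,8H-pyrano[3,2-g]chromen-4-one
Product: 18 (2R,4R)-2-ethynyl-5-methoxy-8,8-dimethyl-10-(3-methylbut-2-en-1-yl)-3,4-dihydro-2H,8H-pyrano[3,2-g]chromen-4-ol, via silylalkynyl chromanol 17 (not isolated)
Conditions: NaBH4, MeOH–THF, 0 °C; then K2CO3, rt
Reagents that add atoms: none
Why: Borohydride reduction followed by base-catalysed methanolysis of the alkynyl C–Si bond: hydride should enter anti to the C2 substituent to give mainly the 2,4-cis alcohol (this centre is removed again in step 11), and carbonate is added only after the ketone has been consumed so that no enolate can open ring C and racemise C2.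

**Step 8**
Reactants: 18 (2R,4R)-2-ethynyl-5-methoxy-8,8-dimethyl-10-(3-methylbut-2-en-1-yl)-3,4-dihydro-2H,8H-pyrano[3,2-g]chromen-4-ol
Product: 19 (2R,4R)-2-ethynyl-5-methoxy-8,8-dimethyl-10-(3-methylbut-2-en-1-yl)-4-(trimethylsilyloxy)-3,4-dihydro-2H,8H-pyrano[3,2-g]chromene
Conditions: TMSCl, imidazole, CH2Cl2, 0 °C
Reagents that add atoms: chlorotrimethylsilane (C[Si](C)(C)Cl)
Why: Standard silylation of a secondary alcohol, which masks the hydroxyl during the organolithium chemistry of step 9 with a group that can later be taken off under conditions far milder than any that cleave a triisopropylsilyl group.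

**Step 9**
Reactants: 19 (2R,4R)-2-ethynyl-5-methoxy-8,8-dimethyl-10-(3-methylbut-2-en-1-yl)-4-(trimethylsilyloxy)-3,4-dihydro-2H,8H-pyrano[3,2-g]chromene
Product: 22 (2R,4R)-5-methoxy-8,8-dimethyl-10-(3-methylbut-2-en-1-yl)-2-[(triisopropylsilyloxy)ethynyl]-4-(trimethylsilyloxy)-3,4-dihydro-2H,8H-pyrano[3,2-g]chromene, via lithium acetylide 20 (not isolated), via lithium ynolate 21 (not isolated)
Conditions: LiN(SiMe3)2, THF, −78 °C; t-BuOOLi (from t-BuOOH and LiN(SiMe3)2), −78 → 0 °C; TIPSOTf, −78 → 0 °C
Reagents that add atoms: tert-butyl hydroperoxide (CC(C)(C)OO); triisopropylsilyl trifluoromethanesulfonate (CC(C)[Si](C(C)C)(C(C)C)OS(=O)(=O)C(F)(F)F)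
Why: Oxidation of a lithium acetylide with lithium tert-butyl peroxide to the lithium ynolate and O-silylation with a bulky silyl triflate (the known route from terminal alkynes to siloxyalkynes): the bulky silicon goes to oxygen and not to carbon, and the sequence is run at the C4 silyl ether level because a C4 ketone would be enolised by the amide base and would open ring C by β-elimination of the aryloxide.

**Step 10**
Reactants: 22 (2R,4R)-5-methoxy-8,8-dimethyl-10-(3-methylbut-2-en-1-yl)-2-[(triisopropylsilyloxy)ethynyl]-4-(trimethylsilyloxy)-3,4-dihydro-2H,8H-pyrano[3,2-g]chromene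
Product: 23 (2R,4R)-5-methoxy-8,8-dimethyl-10-(3-methylbut-2-en-1-yl)-2-[(triisopropylsilyloxy)ethynyl]-3,4-dihydro-2H,8H-pyrano[3,2-g]chromen-4-ol
Conditions: K2CO3 (0.2 equiv), MeOH–THF, 0 °C
Reagents that add atoms: none
Why: Base-catalysed methanolysis of a trimethylsilyl ether: the unhindered Si–O bond of the secondary ether is cleaved within minutes at 0 °C, while the triisopropylsilyl ynol ether, shielded at silicon and exposed to neither acid nor fluoride, should survive the short contact.

**Step 11**
Reactants: 23 (2R,4R)-5-methoxy-8,8-dimethyl-10-(3-methylbut-2-en-1-yl)-2-[(triisopropylsilyloxy)ethynyl]-3,4-dihydro-2H,8H-pyrano[3,2-g]chromen-4-ol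
Product: 24 (2R)-5-methoxy-8,8-dimethyl-10-(3-methylbut-2-en-1-yl)-2-[(triisopropylsilyloxy)ethynyl]-2,3-dihydro-4H,8H-pyrano[3,2-g]chromen-4-one
Conditions: MnO2, CH2Cl2, rt
Reagents that add atoms: none
Why: Heterogeneous MnO2 oxidation of an electron-rich benzylic alcohol under neutral conditions, which should leave the siloxyalkyne, the chromene and the prenyl group alone and, by removing the C4 centre, makes any 4-epimer from step 7 converge on 24.

**Step 12**
Reactants: 25 3-oxocyclobutanecarboxylic acid
Product: 26 3-bromocyclobutanone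
Conditions: HgO, Br2, MgSO4, CH2Cl2, 40 °C
Reagents that add atoms: bromine (BrBr)
Why: Cristol–Firth variant of the Hunsdiecker bromodecarboxylation: the mercury carboxylate reacts with bromine to an acyl hypobromite that loses CO2 in a radical chain and the cyclobutyl radical takes up bromine.

**Step 13**
Reactants: 26 3-bromocyclobutanone
Product: 27 cyclobut-2-en-1-one
Conditions: n-Bu3N, rt, vacuum transfer into a cold trap
Reagents that add atoms: none
Why: E1cB-type β-elimination of HBr from a β-bromo ketone with a tertiary amine, the volatile enone being removed from the base as it forms so that it does not polymerise.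

**Step 14**
Reactants: 24 (2R)-5-methoxy-8,8-dimethyl-10-(3-methylbut-2-en-1-yl)-2-[(triisopropylsilyloxy)ethynyl]-2,3-dihydro-4H,8H-pyrano[3,2-g]chromen-4-one; 27 cyclobut-2-en-1-one
Product: 33 (2R,4R)-4,2'-epoxy-4-hydroxy-5-methoxy-6'-(triisopropylsilyloxy)-6'',6''-dimethyl-8-(3-methylbut-2-en-1-yl)pyrano[2'',3'':7,6]flavan, via vinylketene 28 (not isolated), via vinylcyclobutenone 29 (not isolated), via dienylketene 30 (not isolated), via cyclohexadienone 31 (not isolated), via hydroxyflavanone 32 (not isolated)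
Conditions: PhMe, 80 → 110 °C, sealed tube, 27 (excess) added in portions
Reagents that add atoms: none
Why: At 80 °C cyclobutenone 27 opens (4π) to vinylketene 28, whose carbonyl carbon is attacked by the oxygen-activated alkyne carbon bound to C2, so that the [2+2] adduct 29 has C1'–C2' and C5'–C6' in place; 29 opens again (4π) to dienylketene 30, which closes by 6π electrocyclisation (C2'–C3') to dienone 31 and tautomerises to the 2'-phenol 32. This is the Danheiser benzannulation of a cyclobutenone with a siloxyalkyne, the closest known reaction type, applied here to an alkyne that carries an α-aryloxy stereocentre and a β-ketone. Ring B is thus closed by the 6π electrocyclisation, and the second ring by 6-exo-trig addition of the new 2'-hydroxyl to the C4 ketone, which carries no chelating 5-hydroxyl that would hold it in the open form. The new C4 centre is controlled by C2: the phenol is tethered through C2–C1' and can reach only the carbonyl face syn to the aryl group, which gives the 4R ketal and no other. The selectivity needed is the regiochemistry of the ketene–alkyne [2+2], and it is secured by the polarisation of the siloxyalkyne (nucleophilic at the carbon remote from oxygen), which places C2 on C1' between the two oxygens; C2 itself should not epimerise because the medium is neutral and free of base.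

**Step 15**
Reactants: 33 (2R,4R)-4,2'-epoxy-4-hydroxy-5-methoxy-6'-(triisopropylsilyloxy)-6'',6''-dimethyl-8-(3-methylbut-2-en-1-yl)pyrano[2'',3'':7,6]flavan
Product: 34 (2R,4R)-4,2'-epoxy-4,6'-dihydroxy-5-methoxy-6'',6''-dimethyl-8-(3-methylbut-2-en-1-yl)pyrano[2'',3'':7,6]flavan
Conditions: Bu4NF, AcOH, THF, 0 °C
Reagents that add atoms: none
Why: Fluoride cleavage of an aryl silyl ether, buffered with acetic acid so that no phenoxide or free fluoride base opens the hemiketal or ring C, which keeps both stereocentres untouched.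

**Compound list**
1 | 5-methoxyresorcinol | COc1cc(O)cc(O)c1 | starting material
2 | 1-(2,4-dihydroxy-6-methoxyphenyl)ethan-1-iminium chloride | CC(=[NH2+])c1c(O)cc(O)cc1OC.[Cl-] | intermediate
3 | 1-(2,4-dihydroxy-6-methoxyphenyl)ethanone | CC(=O)c1c(O)cc(O)cc1OC | intermediate
4 | tert-butyl 2-methylbut-3-en-2-yl carbonate | CC(C)(C)OC(=O)OC(C)(C)C=C | starting material
5 | 1-[2-hydroxy-6-methoxy-4-(2-methylbut-3-en-2-yloxy)phenyl]ethanone | CC(=O)c1c(O)cc(OC(C)(C)C=C)cc1OC | intermediate
6 | 4-acetyl-3-hydroxy-5-methoxy-2-(3-methylbut-2-en-1-yl)cyclohexa-3,5-dien-1-one (Claisen dienone, C2 of the ring unassigned) | CC(=O)C1=C(O)C(CC=C(C)C)C(=O)C=C1OC | intermediate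
7 | 1-[2,4-dihydroxy-6-methoxy-3-(3-methylbut-2-en-1-yl)phenyl]ethanone | CC(=O)c1c(O)c(CC=C(C)C)c(O)cc1OC | intermediate
8 | 3-methylbut-2-enal | CC(C)=CC=O | starting material
9 | 4-acetyl-3-hydroxy-5-methoxy-6-(3-methylbut-2-en-1-ylidene)-2-(3-methylbut-2-en-1-yl)cyclohexa-2,4-dien-1-one (quinone methide, side chain cis to the ring carbonyl) | O=C1C(CC=C(C)C)=C(O)C(C(C)=O)=C(OC)/C1=C/C=C(C)C | intermediate
10 | 1-[7-hydroxy-5-methoxy-2,2-dimethyl-8-(3-methylbut-2-en-1-yl)-2H-chromen-6-yl]ethanone | CC(=O)c1c(O)c(CC=C(C)C)c2OC(C)(C)C=Cc2c1OC | intermediate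
11 | (E)-3-(dimethylamino)-1-[7-hydroxy-5-methoxy-2,2-dimethyl-8-(3-methylbut-2-en-1-yl)-2H-chromen-6-yl]prop-2-en-1-one | CN(C)/C=C/C(=O)c1c(O)c(CC=C(C)C)c2OC(C)(C)C=Cc2c1OC | intermediate
12 | 5-methoxy-8,8-dimethyl-10-(3-methylbut-2-en-1-yl)-4H,8H-pyrano[3,2-g]chromen-4-one | O=C1C=COc2c1c(OC)c1c(c2CC=C(C)C)OC(C)(C)C=C1 | intermediate
13 | trimethylsilylacetylene | C#C[Si](C)(C)C | starting material
14 | 4-(tert-butyldimethylsilyloxy)-5-methoxy-8,8-dimethyl-10-(3-methylbut-2-en-1-yl)-8H-pyrano[3,2-g]chromen-1-ium trifluoromethanesulfonate | CC(C)(C)[Si](C)(C)Oc1cc[o+]c2c1c(OC)c1c(c2CC=C(C)C)OC(C)(C)C=C1.[O-]S(=O)(=O)C(F)(F)F | intermediate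
15 | (2R)-4-(tert-butyldimethylsilyloxy)-5-methoxy-8,8-dimethyl-10-(3-methylbut-2-en-1-yl)-2-[(trimethylsilyl)ethynyl]-2H,8H-pyrano[3,2-g]chromene | CC(C)(C)[Si](C)(C)OC1=C[C@H](C#C[Si](C)(C)C)Oc2c1c(OC)c1c(c2CC=C(C)C)OC(C)(C)C=C1 | intermediate
16 | (2R)-5-methoxy-8,8-dimethyl-10-(3-methylbut-2-en-1-yl)-2-[(trimethylsilyl)ethynyl]-2,3-dihydro-4H,8H-pyrano[3,2-g]chromen-4-one | O=C1C[C@H](C#C[Si](C)(C)C)Oc2c1c(OC)c1c(c2CC=C(C)C)OC(C)(C)C=C1 | intermediate
17 | (2R,4R)-5-methoxy-8,8-dimethyl-10-(3-methylbut-2-en-1-yl)-2-[(trimethylsilyl)ethynyl]-3,4-dihydro-2H,8H-pyrano[3,2-g]chromen-4-ol | O[C@@H]1C[C@H](C#C[Si](C)(C)C)Oc2c1c(OC)c1c(c2CC=C(C)C)OC(C)(C)C=C1 | intermediate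
18 | (2R,4R)-2-ethynyl-5-methoxy-8,8-dimethyl-10-(3-methylbut-2-en-1-yl)-3,4-dihydro-2H,8H-pyrano[3,2-g]chromen-4-ol | O[C@@H]1C[C@H](C#C)Oc2c1c(OC)c1c(c2CC=C(C)C)OC(C)(C)C=C1 | intermediate
19 | (2R,4R)-2-ethynyl-5-methoxy-8,8-dimethyl-10-(3-methylbut-2-en-1-yl)-4-(trimethylsilyloxy)-3,4-dihydro-2H,8H-pyrano[3,2-g]chromene | C[Si](C)(C)O[C@@H]1C[C@H](C#C)Oc2c1c(OC)c1c(c2CC=C(C)C)OC(C)(C)C=C1 | intermediate
20 | lithium acetylide of 19 | C[Si](C)(C)O[C@@H]1C[C@H](C#C[Li])Oc2c1c(OC)c1c(c2CC=C(C)C)OC(C)(C)C=C1 | intermediate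
21 | lithium ynolate derived from 20 (O–Li on the alkyne terminus) | C[Si](C)(C)O[C@@H]1C[C@H](C#CO[Li])Oc2c1c(OC)c1c(c2CC=C(C)C)OC(C)(C)C=C1 | intermediate
22 | (2R,4R)-5-methoxy-8,8-dimethyl-10-(3-methylbut-2-en-1-yl)-2-[(triisopropylsilyloxy)ethynyl]-4-(trimethylsilyloxy)-3,4-dihydro-2H,8H-pyrano[3,2-g]chromene | C[Si](C)(C)O[C@@H]1C[C@H](C#CO[Si](C(C)C)(C(C)C)C(C)C)Oc2c1c(OC)c1c(c2CC=C(C)C)OC(C)(C)C=C1 | intermediate
23 | (2R,4R)-5-methoxy-8,8-dimethyl-10-(3-methylbut-2-en-1-yl)-2-[(triisopropylsilyloxy)ethynyl]-3,4-dihydro-2H,8H-pyrano[3,2-g]chromen-4-ol | O[C@@H]1C[C@H](C#CO[Si](C(C)C)(C(C)C)C(C)C)Oc2c1c(OC)c1c(c2CC=C(C)C)OC(C)(C)C=C1 | intermediate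
24 | (2R)-5-methoxy-8,8-dimethyl-10-(3-methylbut-2-en-1-yl)-2-[(triisopropylsilyloxy)ethynyl]-2,3-dihydro-4H,8H-pyrano[3,2-g]chromen-4-one | O=C1C[C@H](C#CO[Si](C(C)C)(C(C)C)C(C)C)Oc2c1c(OC)c1c(c2CC=C(C)C)OC(C)(C)C=C1 | intermediate
25 | 3-oxocyclobutanecarboxylic acid | O=C1CC(C(=O)O)C1 | starting material
26 | 3-bromocyclobutanone | O=C1CC(Br)C1 | intermediate
27 | cyclobut-2-en-1-one | O=C1C=CC1 | intermediate
28 | buta-1,3-dien-1-one (vinylketene) | C=CC=C=O | intermediate
29 | chromanone 24 in which C2 carries a 4-oxo-2-(triisopropylsilyloxy)-3-vinylcyclobut-1-en-1-yl group in place of the alkyne (vinyl-bearing carbon unassigned) | O=C1C[C@H](C3=C(O[Si](C(C)C)(C(C)C)C(C)C)C(C=C)C3=O)Oc2c1c(OC)c1c(c2CC=C(C)C)OC(C)(C)C=C1 | intermediate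
30 | chromanone in which C2 carries a 1-oxo-3-(triisopropylsilyloxy)hexa-1,3,5-trien-2-yl group (ketene carbon cis to the vinyl group) | O=C1C[C@H](C(=C=O)/C(O[Si](C(C)C)(C(C)C)C(C)C)=C\C=C)Oc2c1c(OC)c1c(c2CC=C(C)C)OC(C)(C)C=C1 | intermediate
31 | chromanone in which C2 carries a 6-oxo-2-(triisopropylsilyloxy)cyclohexa-1,3-dien-1-yl group | O=C1C[C@H](C3=C(O[Si](C(C)C)(C(C)C)C(C)C)C=CCC3=O)Oc2c1c(OC)c1c(c2CC=C(C)C)OC(C)(C)C=C1 | intermediate
32 | (2R)-2'-hydroxy-5-methoxy-6'-(triisopropylsilyloxy)-6'',6''-dimethyl-8-(3-methylbut-2-en-1-yl)pyrano[2'',3'':7,6]flavanone | O=C1C[C@H](c3c(O)cccc3O[Si](C(C)C)(C(C)C)C(C)C)Oc2c1c(OC)c1c(c2CC=C(C)C)OC(C)(C)C=C1 | intermediate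
33 | (2R,4R)-4,2'-epoxy-4-hydroxy-5-methoxy-6'-(triisopropylsilyloxy)-6'',6''-dimethyl-8-(3-methylbut-2-en-1-yl)pyrano[2'',3'':7,6]flavan (6'-O-triisopropylsilyl ether of the target) | COc1c2c(c(CC=C(C)C)c3c1[C@@]1(O)C[C@@H](O3)c3c(O[Si](C(C)C)(C(C)C)C(C)C)cccc3O1)OC(C)(C)C=C2 | intermediate
34 | (2R,4R)-4,2'-epoxy-4,6'-dihydroxy-5-methoxy-6'',6''-dimethyl-8-(3-methylbut-2-en-1-yl)pyrano[2'',3'':7,6]flavan (CNP0170313.2) | COc1c2c(c(CC=C(C)C)c3c1[C@@]1(O)C[C@@H](O3)c3c(O)cccc3O1)OC(C)(C)C=C2 | target

**Step count**
Total: 15 steps. Longest linear sequence: 13 steps (steps 1–11, 14, 15); steps 12 and 13 are the two-step side branch to cyclobutenone 27.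

**Steps most likely to fail**

Step 14 (key step). Cyclobutenone may oligomerise, or acylate the new phenol, faster than it opens and adds to the alkyne. At 80–110 °C the propargylic aryloxy group of 24 may also ionise under the push of the ynol ether. The fallback sets out from 24 and no longer uses the strained enone. Vinylketene 28 is generated at room temperature by 1,4-dehydrochlorination of (E)-but-2-enoyl chloride with i-Pr2NEt in toluene (slow addition), so that the [2+2] adduct 29 forms cold. The ammonium salt is filtered off and the solution is warmed to 80 °C only for the electrocyclic stage, which takes 29 through 30, 31 and 32 to 33, where the route is rejoined. Ketene generation from an unsaturated acid chloride and cycloaddition of ketenes to ynol ethers are both known, and no compound outside the list is made.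

Step 10. Methoxide may attack the silicon of the ynol ether as well as that of the trimethylsilyl ether, with loss of the triisopropylsilyl group and collapse of the ynol to a ketene and ester. The fallback sets out from alcohol 18 and avoids the O-protecting group altogether. Two equivalents of LiN(SiMe3)2 in THF at −78 °C give the dilithium alkoxide–acetylide F1. t-BuOOLi oxidises it (−78 → 0 °C) to the dilithium alkoxide–ynolate F2. One equivalent of TIPSCl (−78 → 0 °C) should then silylate only the ynolate oxygen, since a hindered secondary lithium alkoxide peri to the methoxyl reacts slowly with the bulky chlorosilane. Aqueous work-up gives 23 directly, where the route is rejoined. Acetylide oxidation and ynolate trapping with TIPSCl are known, so steps 8–10 are replaced by one operation.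

Step 6. Facial selectivity or turnover may be poor in the addition of the copper acetylide to the electron-rich, 5-methoxy-substituted benzopyrylium ion. The fallback sets out from 12 and 13 and sets the stereocentre by resolution. The alkynylation is run without the chiral ligand (CuI, i-Pr2NEt, TBSOTf; then HCl) and should give, through enol ether 15 and its mirror image, the 2S silyl enol ether F3, the racemate made up of 16 and the 2S ketone F4. Noyori transfer hydrogenation with RuCl(p-cymene)[(R,R)-TsDPEN] and HCO2H–Et3N is then used as a kinetic resolution. The catalyst's preferred hydride delivery (giving 4R) is anti to the C2 substituent only in the 2R ketone, so 16 should be reduced to the cis alcohol 17 while F4 stays behind and is removed by chromatography. The route is rejoined at 17, which is taken on with the K2CO3 part of step 7.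

**Further compounds**
F0 | step 14 | none | none
F1 | step 10 | dilithium salt of 18 (lithium alkoxide at C4, lithium acetylide) | [Li]O[C@@H]1C[C@H](C#C[Li])Oc2c1c(OC)c1c(c2CC=C(C)C)OC(C)(C)C=C1
F2 | step 10 | dilithium alkoxide–ynolate derived from F1 | [Li]O[C@@H]1C[C@H](C#CO[Li])Oc2c1c(OC)c1c(c2CC=C(C)C)OC(C)(C)C=C1
F3 | step 6 | (2S)-4-(tert-butyldimethylsilyloxy)-5-methoxy-8,8-dimethyl-10-(3-methylbut-2-en-1-yl)-2-[(trimethylsilyl)ethynyl]-2H,8H-pyrano[3,2-g]chromene | CC(C)(C)[Si](C)(C)OC1=C[C@@H](C#C[Si](C)(C)C)Oc2c1c(OC)c1c(c2CC=C(C)C)OC(C)(C)C=C1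
F4 | step 6 | (2S)-5-methoxy-8,8-dimethyl-10-(3-methylbut-2-en-1-yl)-2-[(trimethylsilyl)ethynyl]-2,3-dihydro-4H,8H-pyrano[3,2-g]chromen-4-one | O=C1C[C@@H](C#C[Si](C)(C)C)Oc2c1c(OC)c1c(c2CC=C(C)C)OC(C)(C)C=C1
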